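(The numbers are those of an exercise; the result is computed.)

An easy step first: an enzyme that has become spent catalyst A makes no more product, so I ask how much product it made before that happened.

| setting | ochre | teal | green | violet | blue |
|---|---|---|---|---|---|
| substrate | 0.10 M | 0.10 M | 0.10 M | 0.10 M | 0.10 M |
| enzyme | 10 µM | 10 µM | 10 µM | 10 µM | 10 µM |
| impurity | 3.0 µM | 6.0 µM | 12 µM | 25 µM | 50 µM |
| time | 2.0 h | 2.0 h | 2.0 h | 2.0 h | 2.0 h |

    substrate + enzyme ⇌ complex (K1 = 6.9 M⁻¹, k1 = 8.9 × 10⁵ M⁻¹ h⁻¹)
    enzyme + impurity → spent catalyst B (k2 = 4.2 × 10⁵ M⁻¹ h⁻¹)
    complex → enzyme + product (k3 = 1100 h⁻¹)
    substrate + enzyme → spent catalyst A (k4 = 3.2 M⁻¹ h⁻¹)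

- amount of product at the end, in percent of the substrate charged for ochre, teal, green, violet, blue, in this order
- how that number moves from the first to the last of them (hardly changes / falls, then rises / rises, then falls / rises all the way / falls all the way)

- "hardly changes" means that all values lie within two and a half points (for a concentration: within two and a half percent of the largest)
- run time (ochre): 2.0 h

1. Complex lives about 0.0277 s, far less than the run of 2.0 h, so it stays in balance with enzyme: c(complex)/c(enzyme) equals c(substrate)/Km, where Km is 0.146 M.

2. Product forms at 1100 h⁻¹ times c(complex), and spent catalyst A forms at 3.2 M⁻¹ h⁻¹ times c(substrate) times c(enzyme). On dividing, the concentrations cancel and 2350 remains. This is G, the moles of product made for each mole of spent catalyst A formed, a selectivity factor. The impurity does not enter it, so I look for the product in how much enzyme reaches spent catalyst A.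

3. The first setting is the impurity charge. With substrate at its charge, free enzyme goes to spent catalyst B and to spent catalyst A at equal rates at c(impurity) = 0.762 µM, and this crossing lies below each charge here. In ochre, though, impurity is the limiting reagent of its step, 3.0 µM against 10 µM of enzyme. At least 7.00 µM of enzyme is then left for the substrate, which allows 16.5% of product in the end. In blue, impurity exceeds enzyme. Held at its charge, it leaves the substrate a share of 1.50%, which gives 0.353%. So I expect a fall along the row.

4. The second setting is the run time. At the charged substrate, free enzyme is 59.4% of the working enzyme, meaning enzyme plus complex. In blue, with impurity held at its charge, the working enzyme should therefore halve in 0.0548 h, well within the run, so a later reading should change nothing. In ochre, the substrate route on its own should halve the working enzyme in 3.65 h, longer than the run, so the reading should stand well below that end value.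

5. The forecast gives 5.6%, 4.2%, 2.2%, 0.87% and 0.39%, so the number falls all the way, on the ground that “product simply tracks the time-integral of surviving enzyme”. My blue figure stands below its figure.

The flask gives 5.63%, 4.18%, 2.21%, 0.868% and 0.392%, so the number falls all the way, as forecast, and blue stands above my figure. Ochre at 2.00 h holds 23.9% of its catalyst charge as spent catalyst A, and G turns that into 5.63% of the substrate charged. Blue, whose product is unchanged at 20.0 h, holds 1.67% of its catalyst charge as spent catalyst A, and G turns that into 0.392%, beside the reading of 0.392%.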